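**Retrosynthetic overview**
1. Desilylation, equatorial methyl addition to a right-ring C5 ketone, dehydration of a left-ring tertiary carbinol and one allylic oxidation trace the target back to a bicyclic diol.
2. Key disconnection: both six-membered rings are opened at C5–C6 and C5'–C6' in one operation. A twofold nickel-catalysed reductive alkyne–carbonyl cyclisation of an open-chain C39 octaene-diyne keto-aldehyde closes both rings and sets both exocyclic E alkenes by syn addition.
3. The open chain is cut at C15–C15' (Stille) into a left C20 vinyl iodide (ynone end) and a right C19 dienyl stannane (ynal end), each made from an enynal and a C5 phosphonate (HWE, C10=C11).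
4. The enynals come from lithium acetylides and 3-(dimethylamino)-2-methylacrolein; the enantiomeric C3'/C3 carbinols come from Keck methallylation/allylation of one aldehyde, 3,3-dimethylpent-4-ynal, made from 2,2-dimethylpent-4-enal.
5. Ring order: no ring exists until step 19, where the right ring (C1–C6) and the left ring (C1'–C6') form together.

Assumption: the target is read as the (3R,5S,6E,3'S,6'E) all-E isomer with carotenoid locants (right ring C1–C6 with the 5-OH, chain C7–C15 then C15'–C7', left ring C1'–C6'); compounds that bring carbon into the skeleton are numbered reactants, and other atom donors stand under "Reagents that add atoms".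

**Route**

Step 1
Reactants: 1 2,2-dimethylpent-4-enal; 2 dimethyl (1-diazo-2-oxopropyl)phosphonate
Product: 3 3,3-dimethylhex-5-en-1-yne
Conditions: K2CO3, MeOH, 0 °C → rt
Reagents that add atoms: none
Why: Seyferth–Gilbert homologation (Ohira–Bestmann variant) turns the non-enolisable α-quaternary aldehyde into the terminal alkyne under mild carbonate conditions that leave the allyl group alone.

Step 2
Reactants: 3 3,3-dimethylhex-5-en-1-yne
Product: 5 3,3-dimethylpent-4-ynal, via ozonide 4 (not isolated)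
Conditions: O3 (1.0 equiv), CH2Cl2, −78 °C; then Me2S, −78 °C → rt
Reagents that add atoms: ozone, [O-][O+]=O
Why: Ozonolysis with reductive work-up cleaves the monosubstituted alkene much faster than the terminal alkyne, so one equivalent of ozone gives the aldehyde.

Step 3
Reactants: 5 3,3-dimethylpent-4-ynal; 6 tributyl(2-methylprop-2-en-1-yl)stannane
Product: 8 (4R)-2,6,6-trimethyloct-1-en-7-yn-4-ol, via tributylstannyl ether 7 (not isolated)
Conditions: (R)-BINOL (20 mol%), Ti(OiPr)4 (10 mol%), 4 Å MS, CH2Cl2, −20 °C; aq NaHCO3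
Reagents that add atoms: none
Why: Keck asymmetric allylation, in which the (R)-BINOL–titanium catalyst delivers the methallyl group to the Re face of the unbranched aldehyde and so sets the carbinol (R here, the later 3'S centre).

Step 4
Reactants: 8 (4R)-2,6,6-trimethyloct-1-en-7-yn-4-ol
Product: 9 tert-butyldimethyl{[(4R)-2,6,6-trimethyloct-1-en-7-yn-4-yl]oxy}silane
Conditions: TBSCl, imidazole, DMF, rt
Reagents that add atoms: tert-butyldimethylsilyl chloride, CC(C)(C)[Si](C)(C)Cl
Why: Standard silylation of the secondary alcohol gives an ether that survives organolithium, ozone, phosphonate anion, nickel and organocerium steps.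

Step 5
Reactants: 9 tert-butyldimethyl{[(4R)-2,6,6-trimethyloct-1-en-7-yn-4-yl]oxy}silane; 10 (2E)-3-(dimethylamino)-2-methylprop-2-enal
Product: 13 (2E,8R)-8-[(tert-butyldimethylsilyl)oxy]-2,6,6,10-tetramethylundeca-2,10-dien-4-ynal, via lithium acetylide 11 (not isolated), via amino alkoxide adduct 12 (not isolated)
Conditions: n-BuLi, THF, −78 °C; then 10, −78 → 0 °C; then 1 M aq HCl, 0 °C, 10 min
Reagents that add atoms: water, O
Why: Vinylogous formylation, in which the acetylide adds 1,2 to the vinylogous formamide and acid hydrolysis of the enamine with loss of water gives the thermodynamically favoured (E)-2-methyl enynal (C7'–C8' bond, C9' methyl, C10' aldehyde).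

Step 6
Reactants: 13 (2E,8R)-8-[(tert-butyldimethylsilyl)oxy]-2,6,6,10-tetramethylundeca-2,10-dien-4-ynal
Product: 15 (2E,8S)-8-[(tert-butyldimethylsilyl)oxy]-2,6,6-trimethyl-10-oxoundec-2-en-4-ynal, via ozonide 14 (not isolated)
Conditions: O3 (1.0 equiv, Sudan Red 7B end point), CH2Cl2, −78 °C; then Me2S
Reagents that add atoms: ozone, [O-][O+]=O
Why: Chemoselective ozonolysis, since the electron-rich 1,1-disubstituted alkene reacts far faster than the electron-poor enynal alkene or the alkyne, and it unmasks the C5' methyl ketone (the descriptor changes only through priority).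

Step 7
Reactants: 16 (2E)-3-methylpent-2-en-4-yn-1-ol
Product: 17 (3E)-5-bromo-3-methylpent-3-en-1-yne
Conditions: PBr3 (0.4 equiv), Et2O, 0 °C
Reagents that add atoms: phosphorus tribromide, BrP(Br)Br
Why: Bromination of the primary allylic alcohol by SN2 displacement keeps the E alkene.

Step 8
Reactants: 17 (3E)-5-bromo-3-methylpent-3-en-1-yne
Product: 18 diethyl [(2E)-3-methylpent-2-en-4-yn-1-yl]phosphonate
Conditions: P(OEt)3, neat, 100 °C
Reagents that add atoms: triethyl phosphite, CCOP(OCC)OCC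
Why: Michaelis–Arbuzov reaction of the primary allylic bromide.

Step 9
Reactants: 18 diethyl [(2E)-3-methylpent-2-en-4-yn-1-yl]phosphonate
Product: 19 diethyl [(2E,4E)-3-methyl-5-(tributylstannyl)penta-2,4-dien-1-yl]phosphonate
Conditions: Bu3SnH, PdCl2(PPh3)2 (2 mol%), THF, 0 °C
Reagents that add atoms: tributyltin hydride, CCCC[SnH](CCCC)CCCC
Why: Palladium-catalysed syn hydrostannation of the terminal alkyne puts tin on the terminal carbon and gives the (E)-dienyl stannane.

Step 10
Reactants: 19 diethyl [(2E,4E)-3-methyl-5-(tributylstannyl)penta-2,4-dien-1-yl]phosphonate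
Product: 20 diethyl [(2E,4E)-5-iodo-3-methylpenta-2,4-dien-1-yl]phosphonate
Conditions: I2, CH2Cl2, 0 °C
Reagents that add atoms: iodine, II
Why: Iododestannylation replaces tin by iodine with retention of the E geometry.

Step 11
Reactants: 20 diethyl [(2E,4E)-5-iodo-3-methylpenta-2,4-dien-1-yl]phosphonate; 15 (2E,8S)-8-[(tert-butyldimethylsilyl)oxy]-2,6,6-trimethyl-10-oxoundec-2-en-4-ynal
Product: 22 (4S,9E,11E,13E,15E)-4-[(tert-butyldimethylsilyl)oxy]-16-iodo-6,6,10,14-tetramethylhexadeca-9,11,13,15-tetraen-7-yn-2-one, via lithiated phosphonate 21 (not isolated)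
Conditions: LiN(SiMe3)2, THF, −78 °C; then 15, −78 → 0 °C
Reagents that add atoms: none
Why: Horner–Wadsworth–Emmons olefination is E-selective for C10'=C11', and the weakly basic stabilised anion attacks the aldehyde in preference to the methyl ketone without eliminating the β-silyloxy group.

Step 12
Reactants: 5 3,3-dimethylpent-4-ynal; 23 allyltributylstannane
Product: 25 (4S)-6,6-dimethyloct-1-en-7-yn-4-ol, via tributylstannyl ether 24 (not isolated)
Conditions: (S)-BINOL (20 mol%), Ti(OiPr)4 (10 mol%), 4 Å MS, CH2Cl2, −20 °C; aq NaHCO3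
Reagents that add atoms: none
Why: Keck asymmetric allylation with the enantiomeric catalyst adds allyl to the Si face and sets the carbinol that becomes C3 of the right ring (S here, 3R in the target).

Step 13
Reactants: 25 (4S)-6,6-dimethyloct-1-en-7-yn-4-ol
Product: 26 tert-butyl{[(4S)-6,6-dimethyloct-1-en-7-yn-4-yl]oxy}dimethylsilane
Conditions: TBSCl, imidazole, DMF, rt
Reagents that add atoms: tert-butyldimethylsilyl chloride, CC(C)(C)[Si](C)(C)Cl
Why: Standard silylation of the secondary alcohol.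

Step 14
Reactants: 26 tert-butyl{[(4S)-6,6-dimethyloct-1-en-7-yn-4-yl]oxy}dimethylsilane
Product: 28 (3R)-3-[(tert-butyldimethylsilyl)oxy]-5,5-dimethylhept-6-yn-1-ol, via ozonide 27 (not isolated)
Conditions: O3 (1.0 equiv), CH2Cl2, −78 °C; then NaBH4, MeOH, −78 °C → rt
Reagents that add atoms: ozone, [O-][O+]=O
Why: Ozonolysis of the terminal alkene with borohydride work-up gives the primary alcohol (the future C5 aldehyde carbon) and leaves the alkyne and silyl ether alone.

Step 15
Reactants: 28 (3R)-3-[(tert-butyldimethylsilyl)oxy]-5,5-dimethylhept-6-yn-1-ol; 10 (2E)-3-(dimethylamino)-2-methylprop-2-enal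
Product: 31 (2E,8R)-8-[(tert-butyldimethylsilyl)oxy]-10-hydroxy-2,6,6-trimethyldec-2-en-4-ynal, via dilithio derivative 29 (not isolated), via amino alkoxide adduct 30 (not isolated)
Conditions: n-BuLi (2.1 equiv), THF, −78 → 0 °C; then 10, −78 → 0 °C; then 1 M aq HCl, 0 °C, 10 min
Reagents that add atoms: water, O
Why: The same vinylogous formylation as in step 5, run on the alkoxide–acetylide dianion so that the primary hydroxyl needs no protection.

Step 16
Reactants: 19 diethyl [(2E,4E)-3-methyl-5-(tributylstannyl)penta-2,4-dien-1-yl]phosphonate; 31 (2E,8R)-8-[(tert-butyldimethylsilyl)oxy]-10-hydroxy-2,6,6-trimethyldec-2-en-4-ynal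
Product: 33 (3R,8E,10E,12E,14E)-3-[(tert-butyldimethylsilyl)oxy]-5,5,9,13-tetramethyl-15-(tributylstannyl)pentadeca-8,10,12,14-tetraen-6-yn-1-ol, via lithiated phosphonate 32 (not isolated)
Conditions: LiN(SiMe3)2, THF, −78 °C; then 31, −78 → 0 °C
Reagents that add atoms: none
Why: E-selective Horner–Wadsworth–Emmons olefination for C10=C11, in which the stabilised phosphonate anion is too weak a base to be quenched by the free primary alcohol.

Step 17
Reactants: 33 (3R,8E,10E,12E,14E)-3-[(tert-butyldimethylsilyl)oxy]-5,5,9,13-tetramethyl-15-(tributylstannyl)pentadeca-8,10,12,14-tetraen-6-yn-1-ol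
Product: 34 (3R,8E,10E,12E,14E)-3-[(tert-butyldimethylsilyl)oxy]-5,5,9,13-tetramethyl-15-(tributylstannyl)pentadeca-8,10,12,14-tetraen-6-ynal
Conditions: Pr4N[RuO4] (5 mol%), N-methylmorpholine N-oxide, 4 Å MS, CH2Cl2, 0 °C
Reagents that add atoms: none
Why: Ley–Griffith oxidation is neutral and non-acidic, so the primary alcohol becomes the aldehyde without protodestannylation or β-elimination of the silyloxy group.

Step 18
Reactants: 22 (4S,9E,11E,13E,15E)-4-[(tert-butyldimethylsilyl)oxy]-16-iodo-6,6,10,14-tetramethylhexadeca-9,11,13,15-tetraen-7-yn-2-one; 34 (3R,8E,10E,12E,14E)-3-[(tert-butyldimethylsilyl)oxy]-5,5,9,13-tetramethyl-15-(tributylstannyl)pentadeca-8,10,12,14-tetraen-6-ynal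
Product: 35 (3R,8E,10E,12E,14E,16E,18E,20E,22E,28S)-3,28-bis[(tert-butyldimethylsilyl)oxy]-5,5,9,13,18,22,26,26-octamethyl-30-oxohentriaconta-8,10,12,14,16,18,20,22-octaene-6,24-diynal
Conditions: Pd2(dba)3 (5 mol%), AsPh3 (20 mol%), DMF, rt, dark
Reagents that add atoms: none
Why: Stille coupling with zerovalent palladium forms the central C15–C15' sp2–sp2 bond with retention of both alkene geometries and tolerates the ketone, the aldehyde and both alkynes.

Step 19
Reactants: 35 (3R,8E,10E,12E,14E,16E,18E,20E,22E,28S)-3,28-bis[(tert-butyldimethylsilyl)oxy]-5,5,9,13,18,22,26,26-octamethyl-30-oxohentriaconta-8,10,12,14,16,18,20,22-octaene-6,24-diynal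
Product: 37 bicyclic diol (3R,3'S,6E,6'E; right ring C5 secondary carbinol lacking C18; left ring C5' tertiary methyl carbinol; O3 and O3' as TBS ethers), via bis(diethylborinate) 36 (not isolated)
Conditions: Ni(cod)2 [bis(1,5-cyclooctadiene)nickel] (20 mol%), PBu3 (40 mol%), Et3B (5 equiv), toluene/EtOAc, rt, 0.005 M, Ar, dark; aq NH4Cl
Reagents that add atoms: none
Why: Proposed new method: a twofold intramolecular nickel-catalysed reductive alkyne–carbonyl coupling, in which zerovalent nickel binds each 1,3-enyne together with its tethered carbonyl, oxidative cyclisation gives an oxanickelacyclopentene (C5–C6 and C5'–C6' bonds, 6-exo closure fixed by the tether and by the enyne preference for bonding at the alkyne carbon remote from the alkene), Et3B transmetalates and β-hydride elimination followed by C7–H reductive elimination completes a syn addition of C5 and H across each alkyne, so H7 ends cis to C5 and the chain trans to it (6E and 6'E); the closest known reactions are nickel/phosphine/Et3B reductive cyclisations of ynals and the intermolecular nickel-catalysed reductive coupling of 1,3-enynes with ketones; the uncontrolled carbinol configurations at C5 and C5' are erased in steps 20 and 21.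

Step 20
Reactants: 37 bicyclic diol
Product: 38 right-ring C5 ketone (3R,3'S,6E,6'E; left-ring tertiary carbinol unchanged)
Conditions: MnO2 (activated, 20 equiv), CH2Cl2, rt, dark
Reagents that add atoms: none
Why: Allylic oxidation with MnO2 takes only the secondary dienylic C5 carbinol and leaves the tertiary C5' carbinol, the silyl ethers and the polyene.

Step 21
Reactants: 38 right-ring C5 ketone
Product: 39 left-ring C4'=C5' diene with right-ring C5 ketone (3R,3'S,6E,6'E)
Conditions: Ph2S[OC(CF3)2Ph]2 (Martin sulfurane, 1.5 equiv), CH2Cl2, −20 → 0 °C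
Reagents that add atoms: none
Why: Martin sulfurane dehydration of the tertiary allylic carbinol under neutral conditions goes through the polyene-stabilised cation and loses H4' to give the conjugated endocyclic trisubstituted alkene (Zaitsev outcome, as in retro-carotenoid dehydrations), while the ketone and the 3'S centre are untouched.

Step 22
Reactants: 39 left-ring C4'=C5' diene with right-ring C5 ketone
Product: 41 3,3'-bis-O-(tert-butyldimethylsilyl) ether of the target (3R,5S,6E,3'S,6'E), via cerium alkoxide 40 (not isolated)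
Conditions: MeLi, CeCl3, THF, −78 °C; aq NH4Cl
Reagents that add atoms: methyllithium, [Li]C
Why: Organocerium 1,2-addition (non-basic, so no enolisation, β-elimination or conjugate addition), in which the axial C1 methyl blocks the axial trajectory and methyl enters equatorially, giving an axial 5-OH trans to the equatorial 3-OTBS, that is 5S.

Step 23
Reactants: 41 3,3'-bis-O-(tert-butyldimethylsilyl) ether of the target
Product: 42 (3R,5S,6E,3'S,6'E)-all-E-4',5-retro-β,β-carotene-3,5,3'-triol (target)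
Conditions: Bu4NF, THF, 0 °C → rt
Reagents that add atoms: none
Why: Fluoride cleavage of both secondary silyl ethers under non-acidic conditions spares the acid-labile tertiary dienylic alcohol and the polyene.

**Compound list**
1 | 2,2-dimethylpent-4-enal | O=CC(C)(C)CC=C | starting material
2 | dimethyl (1-diazo-2-oxopropyl)phosphonate | CC(=O)C(=[N+]=[N-])P(=O)(OC)OC | starting material
3 | 3,3-dimethylhex-5-en-1-yne | C#CC(C)(C)CC=C | intermediate
4 | 3-(2,2-dimethylbut-3-yn-1-yl)-1,2,4-trioxolane (ozonide, racemic) | C#CC(C)(C)CC1OCOO1 | intermediate (not isolated)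
5 | 3,3-dimethylpent-4-ynal | C#CC(C)(C)CC=O | intermediate
6 | tributyl(2-methylprop-2-en-1-yl)stannane | CC(=C)C[Sn](CCCC)(CCCC)CCCC | starting material
7 | tributylstannyl ether of 8 | C#CC(C)(C)C[C@H](O[Sn](CCCC)(CCCC)CCCC)CC(C)=C | intermediate (not isolated)
8 | (4R)-2,6,6-trimethyloct-1-en-7-yn-4-ol | C#CC(C)(C)C[C@H](O)CC(C)=C | intermediate
9 | tert-butyldimethyl{[(4R)-2,6,6-trimethyloct-1-en-7-yn-4-yl]oxy}silane | C#CC(C)(C)C[C@H](O[Si](C)(C)C(C)(C)C)CC(C)=C | intermediate
10 | (2E)-3-(dimethylamino)-2-methylprop-2-enal | CN(C)/C=C(\C)C=O | starting material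
11 | lithium acetylide of 9 | [Li]C#CC(C)(C)C[C@H](O[Si](C)(C)C(C)(C)C)CC(C)=C | intermediate (not isolated)
12 | lithium alkoxide of the 1,2-adduct of 11 to 10 (carbinol epimers) | CN(C)/C=C(\C)C(O[Li])C#CC(C)(C)C[C@H](O[Si](C)(C)C(C)(C)C)CC(C)=C | intermediate (not isolated)
13 | (2E,8R)-8-[(tert-butyldimethylsilyl)oxy]-2,6,6,10-tetramethylundeca-2,10-dien-4-ynal | O=C/C(C)=C/C#CC(C)(C)C[C@H](O[Si](C)(C)C(C)(C)C)CC(C)=C | intermediate
14 | ozonide of the 1,1-disubstituted alkene of 13 (epimers) | O=C/C(C)=C/C#CC(C)(C)C[C@H](O[Si](C)(C)C(C)(C)C)CC1(C)OCOO1 | intermediate (not isolated)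
15 | (2E,8S)-8-[(tert-butyldimethylsilyl)oxy]-2,6,6-trimethyl-10-oxoundec-2-en-4-ynal | O=C/C(C)=C/C#CC(C)(C)C[C@H](O[Si](C)(C)C(C)(C)C)CC(C)=O | intermediate
16 | (2E)-3-methylpent-2-en-4-yn-1-ol | C#C/C(C)=C/CO | starting material
17 | (3E)-5-bromo-3-methylpent-3-en-1-yne | C#C/C(C)=C/CBr | intermediate
18 | diethyl [(2E)-3-methylpent-2-en-4-yn-1-yl]phosphonate | C#C/C(C)=C/CP(=O)(OCC)OCC | intermediate
19 | diethyl [(2E,4E)-3-methyl-5-(tributylstannyl)penta-2,4-dien-1-yl]phosphonate | CCCC[Sn](CCCC)(CCCC)/C=C/C(C)=C/CP(=O)(OCC)OCC | intermediate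
20 | diethyl [(2E,4E)-5-iodo-3-methylpenta-2,4-dien-1-yl]phosphonate | I/C=C/C(C)=C/CP(=O)(OCC)OCC | intermediate
21 | α-lithio derivative of 20 | I/C=C/C(C)=C/C([Li])P(=O)(OCC)OCC | intermediate (not isolated)
22 | (4S,9E,11E,13E,15E)-4-[(tert-butyldimethylsilyl)oxy]-16-iodo-6,6,10,14-tetramethylhexadeca-9,11,13,15-tetraen-7-yn-2-one (left half) | CC(=O)C[C@@H](O[Si](C)(C)C(C)(C)C)CC(C)(C)C#C/C=C(C)/C=C/C=C(C)/C=C/I | intermediate
23 | allyltributylstannane | C=CC[Sn](CCCC)(CCCC)CCCC | starting material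
24 | tributylstannyl ether of 25 | C#CC(C)(C)C[C@@H](O[Sn](CCCC)(CCCC)CCCC)CC=C | intermediate (not isolated)
25 | (4S)-6,6-dimethyloct-1-en-7-yn-4-ol | C#CC(C)(C)C[C@@H](O)CC=C | intermediate
26 | tert-butyl{[(4S)-6,6-dimethyloct-1-en-7-yn-4-yl]oxy}dimethylsilane | C#CC(C)(C)C[C@@H](O[Si](C)(C)C(C)(C)C)CC=C | intermediate
27 | ozonide of 26 (epimers) | C#CC(C)(C)C[C@@H](O[Si](C)(C)C(C)(C)C)CC1OCOO1 | intermediate (not isolated)
28 | (3R)-3-[(tert-butyldimethylsilyl)oxy]-5,5-dimethylhept-6-yn-1-ol | C#CC(C)(C)C[C@@H](O[Si](C)(C)C(C)(C)C)CCO | intermediate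
29 | dilithio derivative of 28 (alkoxide and acetylide) | [Li]C#CC(C)(C)C[C@@H](O[Si](C)(C)C(C)(C)C)CCO[Li] | intermediate (not isolated)
30 | dilithium alkoxide of the 1,2-adduct of 29 to 10 (carbinol epimers) | CN(C)/C=C(\C)C(O[Li])C#CC(C)(C)C[C@@H](O[Si](C)(C)C(C)(C)C)CCO[Li] | intermediate (not isolated)
31 | (2E,8R)-8-[(tert-butyldimethylsilyl)oxy]-10-hydroxy-2,6,6-trimethyldec-2-en-4-ynal | O=C/C(C)=C/C#CC(C)(C)C[C@@H](O[Si](C)(C)C(C)(C)C)CCO | intermediate
32 | α-lithio derivative of 19 | CCCC[Sn](CCCC)(CCCC)/C=C/C(C)=C/C([Li])P(=O)(OCC)OCC | intermediate (not isolated)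
33 | (3R,8E,10E,12E,14E)-3-[(tert-butyldimethylsilyl)oxy]-5,5,9,13-tetramethyl-15-(tributylstannyl)pentadeca-8,10,12,14-tetraen-6-yn-1-ol | CCCC[Sn](CCCC)(CCCC)/C=C/C(C)=C/C=C/C(C)=C/C#CC(C)(C)C[C@@H](O[Si](C)(C)C(C)(C)C)CCO | intermediate
34 | (3R,8E,10E,12E,14E)-3-[(tert-butyldimethylsilyl)oxy]-5,5,9,13-tetramethyl-15-(tributylstannyl)pentadeca-8,10,12,14-tetraen-6-ynal (right half) | CCCC[Sn](CCCC)(CCCC)/C=C/C(C)=C/C=C/C(C)=C/C#CC(C)(C)C[C@@H](O[Si](C)(C)C(C)(C)C)CC=O | intermediate
35 | (3R,8E,10E,12E,14E,16E,18E,20E,22E,28S)-3,28-bis[(tert-butyldimethylsilyl)oxy]-5,5,9,13,18,22,26,26-octamethyl-30-oxohentriaconta-8,10,12,14,16,18,20,22-octaene-6,24-diynal | CC(=O)C[C@@H](O[Si](C)(C)C(C)(C)C)CC(C)(C)C#C/C=C(C)/C=C/C=C(C)/C=C/C=C/C(C)=C/C=C/C(C)=C/C#CC(C)(C)C[C@@H](O[Si](C)(C)C(C)(C)C)CC=O | intermediate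
36 | bis(diethylborinate) of 37 (C5 and C5' epimers) | CC1(OB(CC)CC)C[C@@H](O[Si](C)(C)C(C)(C)C)CC(C)(C)\C1=C/C=C(C)/C=C/C=C(C)/C=C/C=C/C(C)=C/C=C/C(C)=C/C=C1\C(C)(C)C[C@@H](O[Si](C)(C)C(C)(C)C)CC1OB(CC)CC | intermediate (not isolated)
37 | bicyclic diol: all-E retro octaene with right ring 6-hydroxy-2,2-dimethyl-4-(TBSO)cyclohexylidene and left ring 2-hydroxy-2,6,6-trimethyl-4-(TBSO)cyclohexylidene; 3R,3'S,6E,6'E; C5 and C5' epimer mixtures (left unspecified) | CC1(O)C[C@@H](O[Si](C)(C)C(C)(C)C)CC(C)(C)\C1=C/C=C(C)/C=C/C=C(C)/C=C/C=C/C(C)=C/C=C/C(C)=C/C=C1\C(C)(C)C[C@@H](O[Si](C)(C)C(C)(C)C)CC1O | intermediate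
38 | as 37 with the right-ring C5 carbinol oxidised to the ketone; 3R,3'S,6E,6'E; C5' epimers | CC1(O)C[C@@H](O[Si](C)(C)C(C)(C)C)CC(C)(C)\C1=C/C=C(C)/C=C/C=C(C)/C=C/C=C/C(C)=C/C=C/C(C)=C/C=C1\C(C)(C)C[C@@H](O[Si](C)(C)C(C)(C)C)CC1=O | intermediate
39 | as 38 with the left ring dehydrated to the C4'=C5' diene; 3R,3'S,6E,6'E | CC1=C[C@@H](O[Si](C)(C)C(C)(C)C)CC(C)(C)\C1=C/C=C(C)/C=C/C=C(C)/C=C/C=C/C(C)=C/C=C/C(C)=C/C=C1\C(C)(C)C[C@@H](O[Si](C)(C)C(C)(C)C)CC1=O | intermediate
40 | dichlorocerium alkoxide of 41 | CC1=C[C@@H](O[Si](C)(C)C(C)(C)C)CC(C)(C)\C1=C/C=C(C)/C=C/C=C(C)/C=C/C=C/C(C)=C/C=C/C(C)=C/C=C1\C(C)(C)C[C@@H](O[Si](C)(C)C(C)(C)C)C[C@]1(C)O[Ce](Cl)Cl | intermediate (not isolated)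
41 | 3,3'-bis-O-(tert-butyldimethylsilyl) ether of 42; 3R,5S,6E,3'S,6'E | CC1=C[C@@H](O[Si](C)(C)C(C)(C)C)CC(C)(C)\C1=C/C=C(C)/C=C/C=C(C)/C=C/C=C/C(C)=C/C=C/C(C)=C/C=C1\C(C)(C)C[C@@H](O[Si](C)(C)C(C)(C)C)C[C@]1(C)O | intermediate
42 | (3R,5S,6E,3'S,6'E)-all-E-4',5-retro-β,β-carotene-3,5,3'-triol (CNP0269135.1) | CC1=C[C@@H](O)CC(C)(C)\C1=C/C=C(C)/C=C/C=C(C)/C=C/C=C/C(C)=C/C=C/C(C)=C/C=C1\C(C)(C)C[C@@H](O)C[C@]1(C)O | target

**Totals and risks**
Total steps: 23. Longest linear sequence: 14 (steps 1, 2, 12–23).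

Most likely to fail:

1. Step 19 (twofold nickel cyclisation on the full polyene; the ketone terminus is the less precedented closure, and the long polyene may bind the zerovalent nickel). Fallback, setting out from 34 and 15 and returning at 37: the rings are closed on the short halves before the polyene is joined. Aldehyde 34 is cyclised alone with Ni(cod)2/PBu3/Et3B to the right-ring dienyl stannane carbinol F1. Keto-enynal 15 is olefinated with lithiated 19 to the left ynone stannane F2, which is cyclised under the same nickel conditions (heating is possible on this small substrate) to the left-ring stannane carbinol F3. Iododestannylation of F3 with I2 gives the left-ring vinyl iodide F4, and Stille coupling of F1 with F4 (Pd2(dba)3, AsPh3) gives 37.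

2. Step 21 (endocyclic versus exocyclic elimination, or capture of the polyenyl cation elsewhere). Fallback, from 38 to 39: the elimination is moved from a cation to a palladium π-allyl pathway. The tertiary carbinol of 38 is acetylated (Ac2O, DMAP, Et3N, CH2Cl2, 40 °C) to the tertiary allylic acetate F5. Treatment with Pd(PPh3)4 and Et3N in THF at 50 °C ionises it to the π-allyl palladium complex, and β-hydride elimination from C4' gives diene 39.

3. Step 22 (facial selectivity and clean 1,2-addition to the polyenone). Fallback, from 39 to 42: the free C3 hydroxyl is used to deliver the methyl group. Both silyl ethers of 39 are removed first (HF·pyridine buffered with pyridine, THF, 0 °C) to give the dihydroxy ketone F6. Excess MeMgBr in THF/CH2Cl2 at −78 °C then forms the C3 magnesium alkoxide, which directs methyl to the face syn to O3; this gives the 5-OH trans to the 3-OH and reaches 42 directly.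

**Further compounds**
F1 | step 19 | right-ring dienyl stannane carbinol (34 after reductive cyclisation; 3R,6E; C5 epimers) | CCCC[Sn](CCCC)(CCCC)/C=C/C(C)=C/C=C/C(C)=C/C=C1\C(C)(C)C[C@@H](O[Si](C)(C)C(C)(C)C)CC1O
F2 | step 19 | left ynone stannane: (4S,9E,11E,13E,15E)-4-[(tert-butyldimethylsilyl)oxy]-6,6,10,14-tetramethyl-16-(tributylstannyl)hexadeca-9,11,13,15-tetraen-7-yn-2-one | CC(=O)C[C@@H](O[Si](C)(C)C(C)(C)C)CC(C)(C)C#C/C=C(C)/C=C/C=C(C)/C=C/[Sn](CCCC)(CCCC)CCCC
F3 | step 19 | left-ring stannane carbinol (F2 after reductive cyclisation; 3'S,6'E; C5' epimers) | CC1(O)C[C@@H](O[Si](C)(C)C(C)(C)C)CC(C)(C)\C1=C/C=C(C)/C=C/C=C(C)/C=C/[Sn](CCCC)(CCCC)CCCC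
F4 | step 19 | left-ring vinyl iodide (3'S,6'E; C5' epimers) | CC1(O)C[C@@H](O[Si](C)(C)C(C)(C)C)CC(C)(C)\C1=C/C=C(C)/C=C/C=C(C)/C=C/I
F5 | step 21 | tertiary allylic acetate of 38 (O5' acetate) | CC(=O)OC1(C)C[C@@H](O[Si](C)(C)C(C)(C)C)CC(C)(C)\C1=C/C=C(C)/C=C/C=C(C)/C=C/C=C/C(C)=C/C=C/C(C)=C/C=C1\C(C)(C)C[C@@H](O[Si](C)(C)C(C)(C)C)CC1=O
F6 | step 22 | dihydroxy ketone (39 without silyl groups; 3R,3'S,6E,6'E) | CC1=C[C@@H](O)CC(C)(C)\C1=C/C=C(C)/C=C/C=C(C)/C=C/C=C/C(C)=C/C=C/C(C)=C/C=C1\C(C)(C)C[C@@H](O)CC1=O
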